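Everything rests on cutting the side chain at the unfunctionalised C8'H2–C9'H2 bond (chain numbered C1'–C16' from the quinone ring), the methylene–methylene seam between the methyl-bearing stereocentres C7' and C11'. Because neither carbon of this bond is stereogenic, one copper-catalysed sp3–sp3 cross-coupling should join the complete head and tail with every stereocentre (C5', C7', C11') and the (E)-C2'=C3' alkene already in place. The precursor is a 1,4-dimethoxynaphthalene (the masked quinone ring) carrying the C1'–C8' chain as a primary bromide with C5'–O silylated; its partner is (R)-3,7-dimethyloctylmagnesium bromide, made from citronellyl bromide.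

Key step: step 9

Remark: compounds 1, 3 and 5, allenylboronic acid pinacol ester and (R)-TRIP are taken as catalogue chemicals, with 3 and 5 of high enantiomeric purity.

Step 1
Reactants: 1 1,4-dimethoxy-2-methylnaphthalene
Product: 2 2-(chloromethyl)-1,4-dimethoxy-3-methylnaphthalene
Conditions: (CH2O)n, conc. HCl, AcOH, 50 °C
Reagents that add atoms: formaldehyde (as paraformaldehyde) C=O; hydrogen chloride Cl
Why: Blanc chloromethylation, an electrophilic aromatic substitution that can only occur at C3, the one free position of the ring activated by both methoxy groups.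

Step 2
Reactants: 3 (R)-citronellyl bromide [(6R)-8-bromo-2,6-dimethyloct-2-ene]
Product: 4 (3R)-1-bromo-3,7-dimethyloctane
Conditions: H2 (1 atm), PtO2 (cat.), EtOAc, rt
Reagents that add atoms: none
Why: Heterogeneous hydrogenation of the trisubstituted alkene over Adams' catalyst in a neutral medium should leave the primary C–Br bond and the remote stereocentre (the later C11') untouched.

Step 3
Reactants: 5 (4S)-4-methyldihydrofuran-2(3H)-one [(S)-β-methyl-γ-butyrolactone]
Product: 6 ethyl (3S)-4-bromo-3-methylbutanoate
Conditions: HBr (g), EtOH, 0 °C → rt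
Reagents that add atoms: hydrogen bromide Br; ethanol CCO
Why: Acid-mediated lactone opening (SN2 of bromide at the primary O–CH2 carbon with Fischer esterification), as in the classical preparation of ethyl 4-bromobutanoate; the stereocentre (the later C7') is not at a reacting carbon.

Step 4
Reactants: 6 ethyl (3S)-4-bromo-3-methylbutanoate
Product: 7 (3S)-4-bromo-3-methylbutanal
Conditions: DIBAL-H (1.05 equiv), CH2Cl2, −78 °C; Rochelle salt work-up; used directly
Reagents that add atoms: none
Why: Partial DIBAL-H reduction of an ester stops at the aluminium hemiacetal at −78 °C, and the stereocentre is β to the carbonyl and so cannot epimerise.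

Step 5
Reactants: 7 (3S)-4-bromo-3-methylbutanal
Product: 8 (4S,6S)-7-bromo-6-methylhept-1-yn-4-ol
Conditions: allenyl-B(pin) (1.3 equiv), (R)-TRIP (5 mol%), 4 Å MS, toluene, 0 °C; aqueous work-up
Reagents that add atoms: allenylboronic acid pinacol ester C=C=CB1OC(C)(C)C(C)(C)O1
Why: Chiral phosphoric acid-catalysed propargylation (allenylboration, SE2') through a closed six-membered chair transition state; the (R)-phosphate, the enantiomer meant to direct attack to the Re face of the aldehyde, should set C4 (the later C5') as S under catalyst control, the remote methyl centre having negligible influence.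

Step 6
Reactants: 8 (4S,6S)-7-bromo-6-methylhept-1-yn-4-ol
Product: 9 triethyl{[(4S,6S)-7-bromo-6-methylhept-1-yn-4-yl]oxy}silane
Conditions: Et3SiCl, imidazole, CH2Cl2, 0 °C
Reagents that add atoms: chlorotriethylsilane CC[Si](Cl)(CC)CC
Why: Standard O-silylation, fast enough at 0 °C to outrun 5-exo cyclisation of the γ-bromo alcohol; the triethylsilyl ether should survive Me3Al and the Grignard reagent and fall to dilute acid.

Step 7
Reactants: 9 triethyl{[(4S,6S)-7-bromo-6-methylhept-1-yn-4-yl]oxy}silane; 2 2-(chloromethyl)-1,4-dimethoxy-3-methylnaphthalene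
Product: 11 2-[(2E,5S,7S)-8-bromo-3,7-dimethyl-5-(triethylsilyloxy)oct-2-en-1-yl]-1,4-dimethoxy-3-methylnaphthalene, via alkenyldimethylalane 10 (not isolated)
Conditions: Me3Al (2.2 equiv), Cp2ZrCl2 (0.25 equiv), CH2Cl2, 0 °C → rt; volatiles removed; then 2 (0.9 equiv), NiCl2(PPh3)2/n-BuLi (3 mol% Ni(0)), THF, 0 °C → rt
Reagents that add atoms: trimethylaluminium C[Al](C)C
Why: Negishi zirconium-catalysed syn-methylalumination puts the methyl on the internal alkyne carbon and aluminium on the terminus, and the (E)-alkenylalane should couple with retention with the benzylic chloride under Ni(0) (alkenylalane–benzylic chloride cross-coupling), fixing the (E)-C2'=C3' alkene; the benzylic C–Cl bond should add to Ni(0) far faster than the β-branched alkyl C–Br bond.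

Step 8
Reactants: 4 (3R)-1-bromo-3,7-dimethyloctane
Product: 12 [(3R)-3,7-dimethyloctyl]magnesium bromide
Conditions: Mg turnings, I2 (cat.), THF, 40 °C; used as a titrated solution
Reagents that add atoms: magnesium [Mg]
Why: Grignard formation by magnesium insertion into a primary alkyl bromide; the stereocentre is two carbons from the metal-bearing carbon and is not affected.

Step 9
Reactants: 11 2-[(2E,5S,7S)-8-bromo-3,7-dimethyl-5-(triethylsilyloxy)oct-2-en-1-yl]-1,4-dimethoxy-3-methylnaphthalene; 12 [(3R)-3,7-dimethyloctyl]magnesium bromide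
Product: 14 (2E,5S,7R,11R)-1-(1,4-dimethoxy-3-methylnaphthalen-2-yl)-3,7,11,15-tetramethylhexadec-2-en-5-ol, via coupled triethylsilyl ether 13 (not isolated)
Conditions: 12 (2.5 equiv), Li2CuCl4 (5 mol%), NMP (4 equiv), THF, 0 °C → rt; then 1 M aq. HCl, THF, rt
Reagents that add atoms: none
Why: The Grignard reagent should transmetallate to copper to give a dialkylcuprate, which attacks the primary C8'–Br carbon in an SN2-type oxidative addition and then reductively eliminates from Cu(III) to forge the C8'–C9' sp3–sp3 bond. The closest known reaction type is the Kochi–Cahiez copper-catalysed alkyl–alkyl Kumada coupling (Li2CuCl4, NMP), long used to stitch isoprenoid chains. No ring is closed and no stereocentre is created, so C5', C7' and C11' are carried over unchanged: none is an end of the new bond, and C7' and C11' bear no acidic hydrogen. The step needs chemoselectivity for the C–Br bond over the aryl ethers, the trisubstituted alkene and the silyl ether, and it must outrun 5-exo attack of the C5' oxygen on C8' and E2 elimination across C7'–C8'; the triethylsilyl ether mutes the oxygen, and NMP accelerates the cuprate substitution at the β-branched carbon at 0 °C. Dilute aqueous HCl in the work-up then cleaves the silyl ether, so the free C5' alcohol should be isolated directly.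

Step 10
Reactants: 14 (2E,5S,7R,11R)-1-(1,4-dimethoxy-3-methylnaphthalen-2-yl)-3,7,11,15-tetramethylhexadec-2-en-5-ol
Product: 15 2-[(2E,5S,7R,11R)-5-hydroxy-3,7,11,15-tetramethylhexadec-2-en-1-yl]-3-methylnaphthalene-1,4-dione
Conditions: (NH4)2Ce(NO3)6 (2.5 equiv), MeCN–H2O (4:1), 0 °C
Reagents that add atoms: water O
Why: CAN oxidative demethylation of the 1,4-dimethoxyarene (arene radical cation, water addition at the ipso carbons, loss of methanol) should unveil the 1,4-quinone faster than the isolated trisubstituted alkene or the secondary alcohol is oxidised.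

Compound list
1 | 1,4-dimethoxy-2-methylnaphthalene | COc1c(C)cc(OC)c2ccccc12 | starting material
2 | 2-(chloromethyl)-1,4-dimethoxy-3-methylnaphthalene | COc1c(C)c(CCl)c(OC)c2ccccc12 | intermediate
3 | (R)-citronellyl bromide, (6R)-8-bromo-2,6-dimethyloct-2-ene | BrCC[C@H](C)CCC=C(C)C | starting material
4 | (3R)-1-bromo-3,7-dimethyloctane | BrCC[C@H](C)CCCC(C)C | intermediate
5 | (4S)-4-methyldihydrofuran-2(3H)-one | O=C1C[C@H](C)CO1 | starting material
6 | ethyl (3S)-4-bromo-3-methylbutanoate | CCOC(=O)C[C@H](C)CBr | intermediate
7 | (3S)-4-bromo-3-methylbutanal | O=CC[C@H](C)CBr | intermediate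
8 | (4S,6S)-7-bromo-6-methylhept-1-yn-4-ol | C#CC[C@@H](O)C[C@H](C)CBr | intermediate
9 | triethyl{[(4S,6S)-7-bromo-6-methylhept-1-yn-4-yl]oxy}silane | C#CC[C@@H](O[Si](CC)(CC)CC)C[C@H](C)CBr | intermediate
10 | [(1E,4S,6S)-7-bromo-2,6-dimethyl-4-(triethylsilyloxy)hept-1-en-1-yl]dimethylalane | C[Al](C)/C=C(\C)C[C@@H](O[Si](CC)(CC)CC)C[C@H](C)CBr | intermediate (not isolated)
11 | 2-[(2E,5S,7S)-8-bromo-3,7-dimethyl-5-(triethylsilyloxy)oct-2-en-1-yl]-1,4-dimethoxy-3-methylnaphthalene | COc1c(C)c(C/C=C(\C)C[C@@H](O[Si](CC)(CC)CC)C[C@H](C)CBr)c(OC)c2ccccc12 | intermediate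
12 | [(3R)-3,7-dimethyloctyl]magnesium bromide | Br[Mg]CC[C@H](C)CCCC(C)C | intermediate
13 | triethyl{[(2E,5S,7R,11R)-1-(1,4-dimethoxy-3-methylnaphthalen-2-yl)-3,7,11,15-tetramethylhexadec-2-en-5-yl]oxy}silane | COc1c(C)c(C/C=C(\C)C[C@@H](O[Si](CC)(CC)CC)C[C@H](C)CCC[C@H](C)CCCC(C)C)c(OC)c2ccccc12 | intermediate (not isolated)
14 | (2E,5S,7R,11R)-1-(1,4-dimethoxy-3-methylnaphthalen-2-yl)-3,7,11,15-tetramethylhexadec-2-en-5-ol | COc1c(C)c(C/C=C(\C)C[C@@H](O)C[C@H](C)CCC[C@H](C)CCCC(C)C)c(OC)c2ccccc12 | intermediate
15 | 2-[(2E,5S,7R,11R)-5-hydroxy-3,7,11,15-tetramethylhexadec-2-en-1-yl]-3-methylnaphthalene-1,4-dione | CC1=C(C/C=C(\C)C[C@@H](O)C[C@H](C)CCC[C@H](C)CCCC(C)C)C(=O)c2ccccc2C1=O | target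

Total step count: 10.
Longest linear sequence: 7 steps (5 → 6 → 7 → 8 → 9 → 11 → 14 → 15; steps 3, 4, 5, 6, 7, 9, 10).

Steps most likely to fail

1. Step 9 (key coupling). The cuprate substitution at the β-branched C8' carbon may be slow, so that E2 elimination across C7'–C8', reduction of the bromide by halogen–metal exchange or homocoupling of the Grignard reagent takes over. The fallback sets out from 11 and returns at 13; it replaces the magnesium/copper manifold by a radical-type nickel-catalysed alkyl–alkyl Suzuki coupling. Bromide 4 would be dehydrobrominated (KOtBu, DMSO, rt) to (3R)-3,7-dimethyloct-1-ene F1. F1 would be hydroborated with 9-BBN-H (THF, rt) to B-[(3S)-3,7-dimethyloctyl]-9-borabicyclo[3.3.1]nonane F2. F2 and 11 would then be coupled with NiCl2·glyme, trans-N,N'-dimethylcyclohexane-1,2-diamine, KOtBu and i-BuOH in dioxane at rt to give silyl ether 13, which is hydrolysed to 14 as in step 9.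

2. Step 5 (propargylation). Facial discrimination by the phosphoric acid may be incomplete for an unbranched aliphatic aldehyde, giving C4 epimers that are hard to separate. The fallback sets out from 7 and returns at 8; it sets this centre by resolution of a terminal epoxide in place of a catalyst-controlled addition. Wittig methylenation of 7 (Ph3P=CH2, THF, −78 → 0 °C) would give (4S)-5-bromo-4-methylpent-1-ene F3. Epoxidation (mCPBA, CH2Cl2) would give 2-[(2S)-3-bromo-2-methylpropyl]oxirane F4 as both epoxide epimers. Jacobsen hydrolytic kinetic resolution, with the (salen)Co(III)OAc enantiomer that hydrolyses the (2R)-epoxide, would leave (2S)-2-[(2S)-3-bromo-2-methylpropyl]oxirane F5. Opening of F5 at the terminal carbon with lithium acetylide and BF3·OEt2 (THF, −78 °C) would give 8.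

3. Step 7 (carboalumination and cross-coupling). Methyl transfer from aluminium to the benzylic partner, insertion of Ni(0) into the alkyl C–Br bond or incomplete regiocontrol in the methylalumination may erode the outcome. The fallback sets out from 9 and returns at 11; it separates the two events and reverses the polarity of the coupling. Alane 10, made from 9 as in step 7, would be quenched with I2 (THF, −30 °C) to the vinyl iodide triethyl{[(1E,4S,6S)-7-bromo-1-iodo-2,6-dimethylhept-1-en-4-yl]oxy}silane F6. Chloride 2 would be converted with zinc dust and LiCl (THF, rt) into [(1,4-dimethoxy-3-methylnaphthalen-2-yl)methyl]zinc chloride F7. Pd(PPh3)4-catalysed Negishi coupling of F6 with F7 (THF, rt), in which Pd(0) should select the C(sp2)–I bond over the alkyl bromide, would give 11.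

Further compounds
F1 | step 9 | (3R)-3,7-dimethyloct-1-ene | C=C[C@H](C)CCCC(C)C
F2 | step 9 | B-[(3S)-3,7-dimethyloctyl]-9-borabicyclo[3.3.1]nonane | C1CCC2CCCC1B2CC[C@H](C)CCCC(C)C
F3 | step 5 | (4S)-5-bromo-4-methylpent-1-ene | C=CC[C@H](C)CBr
F4 | step 5 | 2-[(2S)-3-bromo-2-methylpropyl]oxirane (both epoxide epimers) | C1OC1C[C@H](C)CBr
F5 | step 5 | (2S)-2-[(2S)-3-bromo-2-methylpropyl]oxirane | C1[C@@H](O1)C[C@H](C)CBr
F6 | step 7 | triethyl{[(1E,4S,6S)-7-bromo-1-iodo-2,6-dimethylhept-1-en-4-yl]oxy}silane | I/C=C(\C)C[C@@H](O[Si](CC)(CC)CC)C[C@H](C)CBr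
F7 | step 7 | [(1,4-dimethoxy-3-methylnaphthalen-2-yl)methyl]zinc chloride | COc1c(C)c(C[Zn]Cl)c(OC)c2ccccc12
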